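**Retrosynthetic overview**
1. Core numbering used below: C1 (angular methyl carbon), C2, C3, C4 (carbinol with isopropyl), C5 (ring-fusion CH), C6 (acyloxy carbon), C7=C8 (C8 bears methyl), C9 (carbinol), C10; five-membered ring = C1–C5, seven-membered ring = C1, C5–C10.
2. Late disconnections: the vanillate C6–O bond (Yamaguchi esterification), C7=C8 (ring-closing metathesis, closes the seven-membered ring), and C4–isopropyl (organocerium addition to a C4 ketone).
3. Central disconnection: C5–C6 and C1–C10 are made in one radical chain on the bromomethylsilyl ether of (1S)-3-methylcyclopent-2-en-1-ol; the C5–C6 bond closes a temporary five-membered O4–Si–C6–C5–C4 ring, which Tamao–Kumada oxidation later cleaves to give the C6 oxygen of the target.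
4. Enabling feature: on the five-membered ring the C4 oxygen and C6 (on C5) are cis, and C6 itself carries oxygen, so O4–Si–C6 is a natural tether and C6–Si a masked C6–O bond; C10 on C1 is trans to C6, which is what capture of the C1 radical anti to the new ring delivers.
5. Ring order: cyclopentene (from the enone) → temporary oxasilacyclopentane (key step, then cleaved) → seven-membered ring by metathesis.

Key step: step 3

Remark: the antipode of the chiral chromium ligand in step 9 is taken to be the one that gives the 9S carbinol.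

**Step 1**
Reactants: 1 3-methylcyclopent-2-en-1-one
Product: 2 (1S)-3-methylcyclopent-2-en-1-ol
Conditions: (R)-2-methyl-CBS-oxazaborolidine (10 mol %), BH3·SMe2, THF, −20 °C; aqueous work-up
Reagents that add atoms: none
Why: Corey–Bakshi–Shibata reduction, with the enone C=C arm as the large group, should deliver hydride to one carbonyl face and set C4 as S (this oxygen is the tether anchor and is oxidised away in step 6).

**Step 2**
Reactants: 2 (1S)-3-methylcyclopent-2-en-1-ol
Product: 3 (bromomethyl)(dimethyl){[(1S)-3-methylcyclopent-2-en-1-yl]oxy}silane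
Conditions: BrCH2SiMe2Cl, Et3N, DMAP (cat.), CH2Cl2, 0 °C
Reagents that add atoms: (bromomethyl)chlorodimethylsilane, C[Si](C)(Cl)CBr
Why: O-silylation of a secondary allylic alcohol with a chlorosilane and amine base is routine and installs the radical tether without touching the stereocentre.

**Step 3**
Reactants: 3 (bromomethyl)(dimethyl){[(1S)-3-methylcyclopent-2-en-1-yl]oxy}silane
Product: 4 (3aR,4R,6aS)-2,2,4-trimethyl-4-(prop-2-en-1-yl)-3,3a,4,5,6,6a-hexahydro-2H-cyclopenta[d][1,2]oxasilole
Conditions: allyltributylstannane (5 equiv), AIBN (0.2 equiv, in portions), benzene (0.05 M), 80 °C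
Reagents that add atoms: allyltributylstannane, C=CC[Sn](CCCC)(CCCC)CCCC
Why: Tributyltin radical abstracts bromine from 3, the α-silyl radical at C6 adds to C5 of the trisubstituted alkene, and the tertiary C1 radical so formed is captured by allyltributylstannane with release of the chain-carrying tin radical. The closest known reaction types are the Nishiyama–Stork cyclization of (bromomethyl)silyl ethers of cycloalk-2-enols and the Keck allylation of tertiary alkyl radicals, here run as one cyclization–allyl-transfer chain. The one ring closed is the 1-oxa-2-silacyclopentane O4–Si–C6–C5–C4, by a 5-exo-trig closure through the new C5–C6 bond. C5 is set by the tether (the five-membered ring can only be cis-fused, so C6 lands on the face of the C4 oxygen), and C1 is set by allyl delivery to the convex face of this cis-fused bicycle, anti to the new C5–C6 bond, which puts C10 trans and the methyl cis to C6. The step needs 5-exo over 6-endo closure and ring closure before allyl transfer; the methyl on C1 secures the first (hindered distal carbon, tertiary radical formed), and unimolecular cyclization should outrun bimolecular trapping at moderate stannane concentration.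

**Step 4**
Reactants: 4 (3aR,4R,6aS)-2,2,4-trimethyl-4-(prop-2-en-1-yl)-3,3a,4,5,6,6a-hexahydro-2H-cyclopenta[d][1,2]oxasilole
Product: 5 (1S,2S,3R)-2-(hydroxymethyl)-3-methyl-3-(prop-2-en-1-yl)cyclopentan-1-ol
Conditions: 30% H2O2, KF, KHCO3, THF/MeOH, 40 °C
Reagents that add atoms: hydrogen peroxide, OO
Why: Tamao–Kumada oxidation converts the C6–Si bond of the alkoxysilane into C6–OH with retention and frees the C4 hydroxyl, leaving the allyl group untouched.

**Step 5**
Reactants: 5 (1S,2S,3R)-2-(hydroxymethyl)-3-methyl-3-(prop-2-en-1-yl)cyclopentan-1-ol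
Product: 6 (1S,2S,3R)-3-methyl-3-(prop-2-en-1-yl)-2-{[(triethylsilyl)oxy]methyl}cyclopentan-1-ol
Conditions: Et3SiCl (1.05 equiv), imidazole, CH2Cl2, −78 to −40 °C
Reagents that add atoms: chlorotriethylsilane, CC[Si](Cl)(CC)CC
Why: Kinetic silylation should take the primary hydroxyl well ahead of the hindered secondary one.

**Step 6**
Reactants: 6 (1S,2S,3R)-3-methyl-3-(prop-2-en-1-yl)-2-{[(triethylsilyl)oxy]methyl}cyclopentan-1-ol
Product: 7 (2S,3R)-3-methyl-3-(prop-2-en-1-yl)-2-{[(triethylsilyl)oxy]methyl}cyclopentan-1-one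
Conditions: Dess–Martin periodinane, pyridine, CH2Cl2, 0 °C to rt
Reagents that add atoms: none
Why: Buffered Dess–Martin oxidation gives the C4 ketone without β-elimination of the silyloxy group; C5 should hold its configuration because its substituent already sits trans to the larger allyl group on C1.

**Step 7**
Reactants: 7 (2S,3R)-3-methyl-3-(prop-2-en-1-yl)-2-{[(triethylsilyl)oxy]methyl}cyclopentan-1-one
Product: 8 (1R,2S,3R)-3-methyl-1-(propan-2-yl)-3-(prop-2-en-1-yl)-2-{[(triethylsilyl)oxy]methyl}cyclopentan-1-ol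
Conditions: i-PrMgCl, CeCl3, THF, −78 °C
Reagents that add atoms: isopropylmagnesium chloride, CC(C)[Mg]Cl
Why: Organocerium 1,2-addition suppresses enolisation and reduction; the nucleophile should enter trans to the adjacent C5 substituent and to the C1 methyl (both on the same face), setting C4 as R with the hydroxyl cis to C6.

**Step 8**
Reactants: 8 (1R,2S,3R)-3-methyl-1-(propan-2-yl)-3-(prop-2-en-1-yl)-2-{[(triethylsilyl)oxy]methyl}cyclopentan-1-ol
Product: 10 2-[(1R,2S,3R)-3-hydroxy-1-methyl-3-(propan-2-yl)-2-{[(triethylsilyl)oxy]methyl}cyclopentyl]acetaldehyde, via ozonide 9 (not isolated)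
Conditions: O3, CH2Cl2, −78 °C; then PPh3, −78 °C to rt
Reagents that add atoms: ozone, [O-][O+]=O
Why: Ozonolysis with reductive work-up cleaves the only alkene to the C9 aldehyde; a lactol cannot form because the C4 hydroxyl and C10 are trans across the ring.

**Step 9**
Reactants: 10 2-[(1R,2S,3R)-3-hydroxy-1-methyl-3-(propan-2-yl)-2-{[(triethylsilyl)oxy]methyl}cyclopentyl]acetaldehyde
Product: 11 (1R,2S,3R)-3-[(2S)-2-hydroxy-3-methylbut-3-en-1-yl]-3-methyl-1-(propan-2-yl)-2-{[(triethylsilyl)oxy]methyl}cyclopentan-1-ol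
Conditions: 2-bromopropene, CrCl2, NiCl2 (cat.), chiral oxazoline–sulfonamide ligand, Et3N, THF, rt
Reagents that add atoms: 2-bromopropene, C=C(C)Br
Why: Asymmetric Nozaki–Hiyama–Kishi alkenylation tolerates the free tertiary alcohol and the silyl ether, and the chiral chromium complex (reagent control) should set C9 as S.

**Step 10**
Reactants: 11 (1R,2S,3R)-3-[(2S)-2-hydroxy-3-methylbut-3-en-1-yl]-3-methyl-1-(propan-2-yl)-2-{[(triethylsilyl)oxy]methyl}cyclopentan-1-ol
Product: 12 (1R,2S,3R)-3-[(2S)-2-{[tert-butyl(dimethyl)silyl]oxy}-3-methylbut-3-en-1-yl]-3-methyl-1-(propan-2-yl)-2-{[(triethylsilyl)oxy]methyl}cyclopentan-1-ol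
Conditions: TBSOTf (1.1 equiv), 2,6-lutidine, CH2Cl2, −78 °C
Reagents that add atoms: tert-butyldimethylsilyl trifluoromethanesulfonate, CC(C)(C)[Si](C)(C)OS(=O)(=O)C(F)(F)F
Why: Silylation at low temperature should take the secondary allylic hydroxyl and leave the tertiary C4 hydroxyl, which is flanked by isopropyl, untouched.

**Step 11**
Reactants: 12 (1R,2S,3R)-3-[(2S)-2-{[tert-butyl(dimethyl)silyl]oxy}-3-methylbut-3-en-1-yl]-3-methyl-1-(propan-2-yl)-2-{[(triethylsilyl)oxy]methyl}cyclopentan-1-ol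
Product: 13 (1R,2R,5R)-5-[(2S)-2-{[tert-butyl(dimethyl)silyl]oxy}-3-methylbut-3-en-1-yl]-2-hydroxy-5-methyl-2-(propan-2-yl)cyclopentane-1-carbaldehyde
Conditions: (COCl)2, DMSO, CH2Cl2, −78 to −30 °C; then Et3N, −78 °C to rt
Reagents that add atoms: none
Why: Swern conditions cleave and oxidise a primary triethylsilyl ether directly to the aldehyde while the secondary TBS ether and the tertiary alcohol survive; the formyl group stays on the less crowded face (cis to methyl and hydroxyl), so C5 should not epimerise.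

**Step 12**
Reactants: 13 (1R,2R,5R)-5-[(2S)-2-{[tert-butyl(dimethyl)silyl]oxy}-3-methylbut-3-en-1-yl]-2-hydroxy-5-methyl-2-(propan-2-yl)cyclopentane-1-carbaldehyde
Product: 14 (1R,2S,3R)-3-[(2S)-2-{[tert-butyl(dimethyl)silyl]oxy}-3-methylbut-3-en-1-yl]-2-[(1S)-1-hydroxyprop-2-en-1-yl]-3-methyl-1-(propan-2-yl)cyclopentan-1-ol
Conditions: vinylmagnesium bromide (3.5 equiv), THF, −78 °C; aq. NH4Cl
Reagents that add atoms: vinylmagnesium bromide, C=C[Mg]Br
Why: Chelation-controlled Grignard addition: the magnesium alkoxide of the C4 hydroxyl binds the aldehyde oxygen in a six-membered chelate, and vinyl should add to the exposed face, away from the ring and the C1 methyl, setting C6 as S.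

**Step 13**
Reactants: 14 (1R,2S,3R)-3-[(2S)-2-{[tert-butyl(dimethyl)silyl]oxy}-3-methylbut-3-en-1-yl]-2-[(1S)-1-hydroxyprop-2-en-1-yl]-3-methyl-1-(propan-2-yl)cyclopentan-1-ol
Product: 15 (3R,3aS,4S,7S,8aR)-7-{[tert-butyl(dimethyl)silyl]oxy}-6,8a-dimethyl-3-(propan-2-yl)-1,2,3,3a,4,7,8,8a-octahydroazulene-3,4-diol
Conditions: second-generation Grubbs catalyst (5 mol %), CH2Cl2 (0.002 M), 40 °C
Reagents that add atoms: none
Why: Ring-closing metathesis between the vinyl group and the 1,1-disubstituted alkene on the trans-disposed arms should close the trans-fused seven-membered ring and form the trisubstituted C7=C8 bond, whose Z geometry is enforced by the ring.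

**Step 14**
Reactants: 16 4-hydroxy-3-methoxybenzoic acid (vanillic acid)
Product: 18 4-{[tert-butyl(dimethyl)silyl]oxy}-3-methoxybenzoic acid, via silyl ester 17 (not isolated)
Conditions: TBSCl (2.2 equiv), imidazole, DMF, rt; then AcOH/THF/H2O, rt
Reagents that add atoms: tert-butyldimethylsilyl chloride, CC(C)(C)[Si](C)(C)Cl
Why: Exhaustive silylation followed by selective hydrolysis of the labile silyl ester leaves the aryl silyl ether and frees the acid.

**Step 15**
Reactants: 15 (3R,3aS,4S,7S,8aR)-7-{[tert-butyl(dimethyl)silyl]oxy}-6,8a-dimethyl-3-(propan-2-yl)-1,2,3,3a,4,7,8,8a-octahydroazulene-3,4-diol; 18 4-{[tert-butyl(dimethyl)silyl]oxy}-3-methoxybenzoic acid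
Product: 20 (3R,3aS,4S,7S,8aR)-7-{[tert-butyl(dimethyl)silyl]oxy}-3-hydroxy-6,8a-dimethyl-3-(propan-2-yl)-1,2,3,3a,4,7,8,8a-octahydroazulen-4-yl 4-{[tert-butyl(dimethyl)silyl]oxy}-3-methoxybenzoate, via mixed anhydride 19 (not isolated)
Conditions: 18, 2,4,6-trichlorobenzoyl chloride, Et3N, THF, rt; then 15, DMAP, toluene, rt
Reagents that add atoms: none
Why: Yamaguchi esterification should acylate the secondary allylic C6 hydroxyl and not the tertiary C4 hydroxyl, with retention at C6 because only the O–acyl bond is formed.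

**Step 16**
Reactants: 20 (3R,3aS,4S,7S,8aR)-7-{[tert-butyl(dimethyl)silyl]oxy}-3-hydroxy-6,8a-dimethyl-3-(propan-2-yl)-1,2,3,3a,4,7,8,8a-octahydroazulen-4-yl 4-{[tert-butyl(dimethyl)silyl]oxy}-3-methoxybenzoate
Product: 21 (3R,3aS,4S,7S,8aR)-3,7-dihydroxy-6,8a-dimethyl-3-(propan-2-yl)-1,2,3,3a,4,7,8,8a-octahydroazulen-4-yl 4-hydroxy-3-methoxybenzoate
Conditions: HF·pyridine, pyridine, THF, 0 °C to rt
Reagents that add atoms: none
Why: Buffered fluoride desilylation removes the aryl and the secondary allylic silyl ethers and leaves the benzoate ester and all stereocentres untouched.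

**Compound list**
1 | 3-methylcyclopent-2-en-1-one | CC1=CC(=O)CC1 | starting material
2 | (1S)-3-methylcyclopent-2-en-1-ol | CC1=C[C@@H](O)CC1 | intermediate
3 | (bromomethyl)(dimethyl){[(1S)-3-methylcyclopent-2-en-1-yl]oxy}silane | CC1=C[C@@H](O[Si](C)(C)CBr)CC1 | intermediate
4 | (3aR,4R,6aS)-2,2,4-trimethyl-4-(prop-2-en-1-yl)-3,3a,4,5,6,6a-hexahydro-2H-cyclopenta[d][1,2]oxasilole (cis-fused; allyl trans to the ring CH2 on the neighbouring carbon) | C=CC[C@@]1(C)CC[C@@H]2O[Si](C)(C)C[C@H]12 | intermediate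
5 | (1S,2S,3R)-2-(hydroxymethyl)-3-methyl-3-(prop-2-en-1-yl)cyclopentan-1-ol | C=CC[C@@]1(C)CC[C@H](O)[C@@H]1CO | intermediate
6 | (1S,2S,3R)-3-methyl-3-(prop-2-en-1-yl)-2-{[(triethylsilyl)oxy]methyl}cyclopentan-1-ol | C=CC[C@@]1(C)CC[C@H](O)[C@@H]1CO[Si](CC)(CC)CC | intermediate
7 | (2S,3R)-3-methyl-3-(prop-2-en-1-yl)-2-{[(triethylsilyl)oxy]methyl}cyclopentan-1-one | C=CC[C@@]1(C)CCC(=O)[C@@H]1CO[Si](CC)(CC)CC | intermediate
8 | (1R,2S,3R)-3-methyl-1-(propan-2-yl)-3-(prop-2-en-1-yl)-2-{[(triethylsilyl)oxy]methyl}cyclopentan-1-ol | C=CC[C@@]1(C)CC[C@@](O)(C(C)C)[C@@H]1CO[Si](CC)(CC)CC | intermediate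
9 | (1R,2S,3R)-3-methyl-1-(propan-2-yl)-2-{[(triethylsilyl)oxy]methyl}-3-[(1,2,4-trioxolan-3-yl)methyl]cyclopentan-1-ol (ozonide, both epimers at the trioxolane carbon) | O1OCOC1C[C@@]2(C)CC[C@@](O)(C(C)C)[C@@H]2CO[Si](CC)(CC)CC | intermediate
10 | 2-[(1R,2S,3R)-3-hydroxy-1-methyl-3-(propan-2-yl)-2-{[(triethylsilyl)oxy]methyl}cyclopentyl]acetaldehyde | O=CC[C@@]1(C)CC[C@@](O)(C(C)C)[C@@H]1CO[Si](CC)(CC)CC | intermediate
11 | (1R,2S,3R)-3-[(2S)-2-hydroxy-3-methylbut-3-en-1-yl]-3-methyl-1-(propan-2-yl)-2-{[(triethylsilyl)oxy]methyl}cyclopentan-1-ol | C=C(C)[C@@H](O)C[C@@]1(C)CC[C@@](O)(C(C)C)[C@@H]1CO[Si](CC)(CC)CC | intermediate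
12 | (1R,2S,3R)-3-[(2S)-2-{[tert-butyl(dimethyl)silyl]oxy}-3-methylbut-3-en-1-yl]-3-methyl-1-(propan-2-yl)-2-{[(triethylsilyl)oxy]methyl}cyclopentan-1-ol | C=C(C)[C@@H](O[Si](C)(C)C(C)(C)C)C[C@@]1(C)CC[C@@](O)(C(C)C)[C@@H]1CO[Si](CC)(CC)CC | intermediate
13 | (1R,2R,5R)-5-[(2S)-2-{[tert-butyl(dimethyl)silyl]oxy}-3-methylbut-3-en-1-yl]-2-hydroxy-5-methyl-2-(propan-2-yl)cyclopentane-1-carbaldehyde | C=C(C)[C@@H](O[Si](C)(C)C(C)(C)C)C[C@@]1(C)CC[C@@](O)(C(C)C)[C@@H]1C=O | intermediate
14 | (1R,2S,3R)-3-[(2S)-2-{[tert-butyl(dimethyl)silyl]oxy}-3-methylbut-3-en-1-yl]-2-[(1S)-1-hydroxyprop-2-en-1-yl]-3-methyl-1-(propan-2-yl)cyclopentan-1-ol | C=C(C)[C@@H](O[Si](C)(C)C(C)(C)C)C[C@@]1(C)CC[C@@](O)(C(C)C)[C@@H]1[C@@H](O)C=C | intermediate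
15 | (3R,3aS,4S,7S,8aR)-7-{[tert-butyl(dimethyl)silyl]oxy}-6,8a-dimethyl-3-(propan-2-yl)-1,2,3,3a,4,7,8,8a-octahydroazulene-3,4-diol | O[C@H]1C=C(C)[C@@H](O[Si](C)(C)C(C)(C)C)C[C@@]2(C)CC[C@@](O)(C(C)C)[C@H]12 | intermediate
16 | 4-hydroxy-3-methoxybenzoic acid (vanillic acid) | COc1cc(C(=O)O)ccc1O | starting material
17 | tert-butyl(dimethyl)silyl 4-{[tert-butyl(dimethyl)silyl]oxy}-3-methoxybenzoate | COc1cc(C(=O)O[Si](C)(C)C(C)(C)C)ccc1O[Si](C)(C)C(C)(C)C | intermediate
18 | 4-{[tert-butyl(dimethyl)silyl]oxy}-3-methoxybenzoic acid | COc1cc(C(=O)O)ccc1O[Si](C)(C)C(C)(C)C | intermediate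
19 | 4-{[tert-butyl(dimethyl)silyl]oxy}-3-methoxybenzoic 2,4,6-trichlorobenzoic anhydride | COc1cc(C(=O)OC(=O)c2c(Cl)cc(Cl)cc2Cl)ccc1O[Si](C)(C)C(C)(C)C | intermediate
20 | (3R,3aS,4S,7S,8aR)-7-{[tert-butyl(dimethyl)silyl]oxy}-3-hydroxy-6,8a-dimethyl-3-(propan-2-yl)-1,2,3,3a,4,7,8,8a-octahydroazulen-4-yl 4-{[tert-butyl(dimethyl)silyl]oxy}-3-methoxybenzoate | COc1cc(C(=O)O[C@H]2C=C(C)[C@@H](O[Si](C)(C)C(C)(C)C)C[C@@]3(C)CC[C@@](O)(C(C)C)[C@H]23)ccc1O[Si](C)(C)C(C)(C)C | intermediate
21 | (3R,3aS,4S,7S,8aR)-3,7-dihydroxy-6,8a-dimethyl-3-(propan-2-yl)-1,2,3,3a,4,7,8,8a-octahydroazulen-4-yl 4-hydroxy-3-methoxybenzoate | COc1cc(C(=O)O[C@H]2C=C(C)[C@@H](O)C[C@@]3(C)CC[C@@](O)(C(C)C)[C@H]23)ccc1O | target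

**Step count**
Total step count: 16. Longest linear sequence: 15 steps (steps 1–13, 15, 16).

**Steps most likely to fail**

Step 3. The chain may break down through allyl transfer to the α-silyl radical before ring closure, or through slow capture of the hindered tertiary C1 radical, which would lose the quaternary centre. The fallback builds C1 first by polar chemistry and gives up the tether; it sets out from compound 1 and comes back at compound 10. Copper-catalysed enantioselective conjugate addition of diisobutyl(vinyl)aluminium to 1 (Cu(OTf)2, chiral N-heterocyclic carbene ligand), with trapping of the enolate by Me3SiOTf, should give {[(3R)-3-ethenyl-3-methylcyclopent-1-en-1-yl]oxy}(trimethyl)silane F1. A Sc(OTf)3-catalysed Mukaiyama aldol of F1 with aqueous formaldehyde should give (2S,3R)-3-ethenyl-2-(hydroxymethyl)-3-methylcyclopentan-1-one F2; vinyl and methyl differ little in size, so the C5 epimers would have to be separated and the wrong one recycled by base equilibration. Silylation with Et3SiCl and imidazole should give the triethylsilyl ether F3. Isopropylcerium addition as in step 7 should give the tertiary alcohol F4. Hydroboration with 9-BBN and oxidation with NaOH/H2O2 should give the primary alcohol F5, and Dess–Martin oxidation of F5 leads to 10.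

Step 9. The chiral chromium complex may discriminate poorly between the faces of an aldehyde that is remote from every stereocentre. The fallback replaces C–C bond formation under reagent control by a reagent-controlled reduction; it sets out from compound 10 and comes back at compound 11. Isopropenylmagnesium bromide added to 10 should give the allylic alcohol as both C9 epimers F6. Dess–Martin oxidation of the secondary allylic hydroxyl of F6 should give the isopropenyl ketone F7. Corey–Bakshi–Shibata reduction of F7 with the (R)-oxazaborolidine and catecholborane, with the isopropenyl group as the large substituent, should give 11.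

Step 12. The vinyl addition may run through a non-chelated transition state and give poor facial selectivity at C6, or the magnesium aldolate may suffer retro-aldol cleavage. The fallback sets the C6 configuration after ring closure; it sets out from compound 15 obtained as a mixture of C6 epimers (both epimers of 14 should cyclise in step 13) and comes back at compound 15 as the single 4S isomer. Oxidation of the allylic alcohol mixture with MnO2 should give the cycloheptenone F8. Evans–Saksena reduction of F8 with Me4NBH(OAc)3 in MeCN/AcOH should deliver hydride from boron bound to the cis C4 hydroxyl to the same face of the C6 carbonyl and give 15.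

Further compounds
F1 | step 3 | {[(3R)-3-ethenyl-3-methylcyclopent-1-en-1-yl]oxy}(trimethyl)silane | C=C[C@@]1(C)CCC(O[Si](C)(C)C)=C1
F2 | step 3 | (2S,3R)-3-ethenyl-2-(hydroxymethyl)-3-methylcyclopentan-1-one | C=C[C@@]1(C)CCC(=O)[C@@H]1CO
F3 | step 3 | (2S,3R)-3-ethenyl-3-methyl-2-{[(triethylsilyl)oxy]methyl}cyclopentan-1-one | C=C[C@@]1(C)CCC(=O)[C@@H]1CO[Si](CC)(CC)CC
F4 | step 3 | (1R,2S,3R)-3-ethenyl-3-methyl-1-(propan-2-yl)-2-{[(triethylsilyl)oxy]methyl}cyclopentan-1-ol | C=C[C@@]1(C)CC[C@@](O)(C(C)C)[C@@H]1CO[Si](CC)(CC)CC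
F5 | step 3 | (1R,2S,3R)-3-(2-hydroxyethyl)-3-methyl-1-(propan-2-yl)-2-{[(triethylsilyl)oxy]methyl}cyclopentan-1-ol | OCC[C@@]1(C)CC[C@@](O)(C(C)C)[C@@H]1CO[Si](CC)(CC)CC
F6 | step 9 | (1R,2S,3R)-3-(2-hydroxy-3-methylbut-3-en-1-yl)-3-methyl-1-(propan-2-yl)-2-{[(triethylsilyl)oxy]methyl}cyclopentan-1-ol (both epimers at the side-chain carbinol) | C=C(C)C(O)C[C@@]1(C)CC[C@@](O)(C(C)C)[C@@H]1CO[Si](CC)(CC)CC
F7 | step 9 | 1-[(1R,2S,3R)-3-hydroxy-1-methyl-3-(propan-2-yl)-2-{[(triethylsilyl)oxy]methyl}cyclopentyl]-3-methylbut-3-en-2-one | C=C(C)C(=O)C[C@@]1(C)CC[C@@](O)(C(C)C)[C@@H]1CO[Si](CC)(CC)CC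
F8 | step 12 | (3R,3aR,7S,8aR)-7-{[tert-butyl(dimethyl)silyl]oxy}-3-hydroxy-6,8a-dimethyl-3-(propan-2-yl)-2,3,3a,7,8,8a-hexahydroazulen-4(1H)-one | O=C1C=C(C)[C@@H](O[Si](C)(C)C(C)(C)C)C[C@@]2(C)CC[C@@](O)(C(C)C)[C@H]12
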